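Atom numbers follow the target SMILES from left to right (C1 exo-methylene carbon, C16 hemiketal carbon, C20 peroxy carbon); ring A is the cyclobutane, ring B the nine-membered ring.
Cuts, last bond first: the ring-B oxirane, the acetate, O–C20 and O–C16 of the dioxine (epoxide perhydrolysis, hemiperketal closure), C16–C18 (acetylide plus aldehyde), C2–C3 of ring B (vinyl iodide plus aldehyde, C3–O removed afterwards), C4–C5 (oxirane opening), C7–C8 (carboalumination), C11–C12 and C13–C14 of ring A ([2+2]).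
Forward order: ring A by allenoate–alkene cycloaddition, then the C3–C10 arm and the 2-iodoalkene, then ring B, then the dioxine ring, the oxirane last.
Enabling feature: the exocyclic C1=C2 double bond of ring B lies next to C3, so a 2-iodoalkene at C2 and an aldehyde at C3 place the exo-methylene in the ring closure itself.
Stereochemistry: C11/C14 from the E-alkene geometry plus a chiral Lewis acid; C12 by ketone equilibration; C5=C7 (E) by syn-carboalumination; C20 from (S)-2-methylglycidol with inversion; C16 thermodynamic; C5/C7 oxirane by outer-face attack on ring B.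
Key step: step 15

Assumption: the hemiperketal carbon C16 equilibrates by ring–chain tautomerism, and the configuration drawn for the target (hydroxyl cis to the acetoxymethyl group) is taken to be the one favoured at equilibrium.

Step 1
Reactants: 1 pent-4-yn-1-ol
Product: 3 ethyl (2E)-2-methylhept-2-en-6-ynoate, via pent-4-ynal 2 (not isolated)
Conditions: PhI(OAc)2, TEMPO (2,2,6,6-tetramethylpiperidin-1-oxyl, 10 mol %), CH2Cl2, rt; then Ph3P=C(CH3)CO2Et, rt
Reagents that add atoms: ethyl 2-(triphenylphosphoranylidene)propanoate, CCOC(=O)C(C)=P(c1ccccc1)(c1ccccc1)c1ccccc1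
Why: Oxoammonium oxidation stops at the aldehyde, and the Wittig reaction of the stabilised ylide in the same flask should give the E-enoate, which places the future C10 chain cis to the future C15 methyl group.

Step 2
Reactants: 3 ethyl (2E)-2-methylhept-2-en-6-ynoate
Product: 4 (2E)-2-methylhept-2-en-6-yn-1-ol
Conditions: i-Bu2AlH (2.2 equiv), CH2Cl2, −78 °C; Rochelle salt work-up
Reagents that add atoms: none
Why: 1,2-Reduction of the enoate by the aluminium hydride gives the allylic alcohol and leaves the alkene geometry and the terminal alkyne untouched.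

Step 3
Reactants: 4 (2E)-2-methylhept-2-en-6-yn-1-ol
Product: 5 tert-butyl{[(2E)-2-methylhept-2-en-6-yn-1-yl]oxy}diphenylsilane
Conditions: t-BuPh2SiCl, imidazole, CH2Cl2, rt
Reagents that add atoms: tert-butyl(chloro)diphenylsilane, CC(C)(C)[Si](Cl)(c1ccccc1)c1ccccc1
Why: Silylation of the primary alcohol; the bulky, weakly basic silyl ether is chosen to resist the Lewis acid of step 5 and the acid of step 13.

Step 4
Reactants: 6 but-3-ynoic acid
Product: 8 2,2,2-trifluoroethyl buta-2,3-dienoate, via 2,2,2-trifluoroethyl but-3-ynoate 7 (not isolated)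
Conditions: CF3CH2OH, DCC, CH2Cl2, 0 °C; then Et3N (10 mol %), rt
Reagents that add atoms: 2,2,2-trifluoroethanol, OCC(F)(F)F
Why: Carbodiimide (Steglich-type) esterification followed by amine-mediated propargyl-to-allenyl isomerisation of the β,γ-alkynoate gives the electron-poor allenoate.

Step 5
Reactants: 5 tert-butyl{[(2E)-2-methylhept-2-en-6-yn-1-yl]oxy}diphenylsilane; 8 2,2,2-trifluoroethyl buta-2,3-dienoate
Product: 9 2,2,2-trifluoroethyl 2-[(2S,3S)-2-(but-3-yn-1-yl)-3-({[tert-butyl(diphenyl)silyl]oxy}methyl)-3-methylcyclobutylidene]acetate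
Conditions: (S)-1-(2-methylphenyl)-3,3-diphenyltetrahydro-1H,3H-pyrrolo[1,2-c][1,3,2]oxazaborole activated with AlBr3 (20 mol % each), CH2Cl2, −78 to −40 °C
Reagents that add atoms: none
Why: Lewis acid-catalysed enantioselective allenoate–alkene [2+2] cycloaddition, a reaction type known for trisubstituted alkenes: C11 attacks the central allenoate carbon and the tertiary C14 cation is captured by the γ-carbon, so C11–C12 and C13–C14 form with retention of the E geometry (C10 chain cis to the C14 methyl), while the chiral boron Lewis acid selects the alkene face, the catalyst antipode being the one that leads to the (2S,3S) adduct.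

Step 6
Reactants: 9 the cycloadduct
Product: 10 2-[(2S,3S)-2-(but-3-yn-1-yl)-3-({[tert-butyl(diphenyl)silyl]oxy}methyl)-3-methylcyclobutylidene]ethan-1-ol
Conditions: i-Bu2AlH (2.5 equiv), CH2Cl2, −78 °C
Reagents that add atoms: none
Why: 1,2-Reduction of the activated ester to the primary allylic alcohol without touching the exocyclic alkene.

Step 7
Reactants: 10 the allylic alcohol
Product: 13 tert-butyl{[(1S,2S)-2-(but-3-yn-1-yl)-3-ethenyl-1-methylcyclobutyl]methoxy}diphenylsilane (C12 epimers), via sulfonylhydrazine adduct 11 (not isolated), via allylic diazene 12 (not isolated)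
Conditions: 2-nitrobenzenesulfonylhydrazide, PPh3, diethyl azodicarboxylate, THF, −30 °C; then 23 °C
Reagents that add atoms: none
Why: Mitsunobu N-alkylation, loss of sulfinic acid and retro-ene extrusion of N2 from the allylic diazene (reductive 1,3-transposition of an allylic alcohol) move the double bond out of the ring and deliver hydrogen to C12, whose configuration is left open because step 10 sets it.

Step 8
Reactants: 13 the vinylcyclobutane; 14 oxirane
Product: 17 (3E)-6-[(1S,2S)-2-({[tert-butyl(diphenyl)silyl]oxy}methyl)-4-ethenyl-2-methylcyclobutyl]-4-methylhex-3-en-1-ol (C12 epimers), via alkenyldimethylalane 15 (not isolated), via lithium alkenylalanate 16 (not isolated)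
Conditions: Me3Al (3 equiv), Cp2ZrCl2 (25 mol %), CH2Cl2, 0 °C to rt; volatiles removed; n-BuLi, THF/hexane, −78 °C; oxirane, −78 °C to rt
Reagents that add atoms: trimethylaluminium, C[Al](C)C
Why: Zirconium-catalysed syn-carboalumination (Negishi) puts methyl on C7 and aluminium on C5 on the same side, and the lithium alanate opens oxirane with retention at C5, so C5=C7 is E; the monosubstituted vinyl group reacts far more slowly than the terminal alkyne.

Step 9
Reactants: 17 the homoallylic alcohol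
Product: 18 tert-butyl{[(1S,2S)-2-[(3E)-6-{[tert-butyl(dimethyl)silyl]oxy}-3-methylhex-3-en-1-yl]-3-ethenyl-1-methylcyclobutyl]methoxy}diphenylsilane (C12 epimers)
Conditions: t-BuMe2SiCl, imidazole, CH2Cl2, rt
Reagents that add atoms: tert-butyl(chloro)dimethylsilane, CC(C)(C)[Si](C)(C)Cl
Why: Silylation shields the homoallylic alcohol from iodoetherification in step 12 and can later be removed next to the diphenylsilyl ether.

Step 10
Reactants: 18 the bis-silyl ether
Product: 20 1-[(1R,2S,3S)-2-[(3E)-6-{[tert-butyl(dimethyl)silyl]oxy}-3-methylhex-3-en-1-yl]-3-({[tert-butyl(diphenyl)silyl]oxy}methyl)-3-methylcyclobutyl]ethan-1-one, via ketone epimer mixture 19 (not isolated)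
Conditions: PdCl2 (10 mol %), CuCl (1 equiv), O2 (1 atm), DMF/H2O 7:1, rt; then K2CO3, MeOH, rt
Reagents that add atoms: water, O
Why: Tsuji–Wacker oxidation by divalent palladium converts only the monosubstituted alkene into the methyl ketone, and base equilibration through the enolate sets C12 as the trans-1,2 isomer in which acetyl, C10 chain and silyloxymethyl group are all pseudo-equatorial.

Step 11
Reactants: 20 the methyl ketone
Product: 21 the hydrazone of 20, (1R,2S,3S)-configured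
Conditions: N2H4·H2O, Et3N, EtOH, 70 °C
Reagents that add atoms: hydrazine, NN
Why: Condensation to the hydrazone, with the amine base suppressing azine formation.

Step 12
Reactants: 21 the hydrazone
Product: 22 tert-butyl{[(3E)-6-[(1S,2S,4R)-2-({[tert-butyl(diphenyl)silyl]oxy}methyl)-4-(1-iodoethenyl)-2-methylcyclobutyl]-4-methylhex-3-en-1-yl]oxy}dimethylsilane
Conditions: iodine, 1,1,3,3-tetramethylguanidine, THF, 0 °C to rt
Reagents that add atoms: iodine, [I][I]
Why: Barton vinyl iodide synthesis: iodination of the hydrazone, loss of N2 and base-induced elimination towards the methyl group give the 2-iodo-1-alkene, the alternative alkylidenecyclobutane being strained.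

Step 13
Reactants: 22 the vinyl iodide
Product: 23 (3E)-6-[(1S,2S,4R)-2-({[tert-butyl(diphenyl)silyl]oxy}methyl)-4-(1-iodoethenyl)-2-methylcyclobutyl]-4-methylhex-3-en-1-ol
Conditions: camphor-10-sulfonic acid (10 mol %), MeOH/CH2Cl2 1:1, 0 °C
Reagents that add atoms: none
Why: Acid-catalysed methanolysis removes the primary dimethylsilyl ether much faster than the diphenylsilyl ether.

Step 14
Reactants: 23 the iodo alcohol
Product: 24 (3E)-6-[(1S,2S,4R)-2-({[tert-butyl(diphenyl)silyl]oxy}methyl)-4-(1-iodoethenyl)-2-methylcyclobutyl]-4-methylhex-3-enal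
Conditions: Dess–Martin periodinane, NaHCO3, CH2Cl2, 0 °C; filtered and used at once
Reagents that add atoms: none
Why: Dess–Martin oxidation under buffered, non-basic conditions gives the β,γ-unsaturated aldehyde without migration of the C5=C7 double bond.

Step 15
Reactants: 24 the iodo aldehyde
Product: 26 (1S,4E,9R,11S)-11-({[tert-butyl(diphenyl)silyl]oxy}methyl)-4,11-dimethyl-8-methylidenebicyclo[7.2.0]undec-4-en-7-ol (C3 epimers), via alkenylchromium dichloride 25 (not isolated)
Conditions: CrCl2 (10 equiv), NiCl2 (2 mol %), degassed DMSO/THF 3:1, rt, 24 added slowly to a final 2 mM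
Reagents that add atoms: none
Why: NiCl2 is reduced by divalent chromium to zerovalent nickel, which inserts into the C2–I bond and hands the alkenyl group to trivalent chromium; the alkenylchromium species 25 then adds to the C3 aldehyde through a chromium-bound transition state and forms C2–C3. The closest known reaction is the intramolecular Nozaki–Hiyama–Kishi coupling of 2-iodo-1-alkenes with aldehydes to medium-ring allylic alcohols. Ring B (C2, C3, C4, C5, C7, C9, C10, C11, C12) closes in a 9-exo-trig addition to the carbonyl group, with the exo-methylene already in place. The new stereocentre C3 is not controlled and need not be, because both epimers lose the hydroxyl in step 17. The step needs carbonyl addition without enolisation or conjugation of the β,γ-unsaturated aldehyde, which the non-basic organochromium reagent provides, and ring closure ahead of oligomerisation, which high dilution and the trans-disubstituted cyclobutane holding the two arms on neighbouring carbons should secure.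

Step 16
Reactants: 26 the dienol
Product: 27 (1S,4E,9R,11S)-11-({[tert-butyl(diphenyl)silyl]oxy}methyl)-4,11-dimethyl-8-methylidenebicyclo[7.2.0]undec-4-en-7-yl methyl carbonate (C3 epimers)
Conditions: ClCO2Me, pyridine, 4-(dimethylamino)pyridine (10 mol %), CH2Cl2, 0 °C
Reagents that add atoms: methyl chloroformate, COC(=O)Cl
Why: Acylation of the allylic alcohol under nucleophilic catalysis gives the ionisable allylic carbonate from both epimers.

Step 17
Reactants: 27 the allylic carbonate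
Product: 28 tert-butyl{[(1S,4E,9R,11S)-4,11-dimethyl-8-methylidenebicyclo[7.2.0]undec-4-en-11-yl]methoxy}diphenylsilane
Conditions: Pd(OAc)2 (5 mol %), n-Bu3P (10 mol %), HCO2H, Et3N, THF, 40 °C
Reagents that add atoms: none
Why: Tsuji–Mandai formate hydrogenolysis: zerovalent palladium ionises the carbonate to the C1–C2–C3 π-allyl complex, formate replaces methoxide, and decarboxylative hydride transfer from the σ-allyl form bound at primary C1 reaches the more substituted C3, so the exo-methylene is kept and both C3 epimers converge.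

Step 18
Reactants: 28 the diene silyl ether
Product: 29 [(1S,4E,9R,11S)-4,11-dimethyl-8-methylidenebicyclo[7.2.0]undec-4-en-11-yl]methanol
Conditions: Bu4NF, THF, rt
Reagents that add atoms: none
Why: Fluoride-driven desilylation; nothing else in the molecule is fluoride-sensitive.

Step 19
Reactants: 29 the neopentyl alcohol
Product: 30 (1S,4E,9R,11S)-4,11-dimethyl-8-methylidenebicyclo[7.2.0]undec-4-ene-11-carbaldehyde
Conditions: Dess–Martin periodinane, NaHCO3, CH2Cl2, 0 °C to rt
Reagents that add atoms: none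
Why: Dess–Martin oxidation gives a non-enolisable aldehyde at C16.

Step 20
Reactants: 31 [(2S)-2-methyloxiran-2-yl]methanol
Product: 33 (2S)-2-ethynyl-2-methyloxirane, via (2R)-2-methyloxirane-2-carbaldehyde 32 (not isolated)
Conditions: PhI(OAc)2, TEMPO (10 mol %), CH2Cl2, 0 °C; then MeOH, K2CO3, dimethyl (1-diazo-2-oxopropyl)phosphonate, 0 °C to rt; distilled as an ethereal solution
Reagents that add atoms: dimethyl (1-diazo-2-oxopropyl)phosphonate, COP(=O)(OC)C(=[N+]=[N-])C(C)=O
Why: Oxoammonium oxidation and Ohira–Bestmann (Seyferth–Gilbert) homologation in one flask turn CH2OH into C≡CH without touching the quaternary epoxide carbon, whose configuration is therefore kept.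

Step 21
Reactants: 30 the C16 aldehyde; 33 (2S)-2-ethynyl-2-methyloxirane
Product: 35 1-[(1S,4E,9R,11S)-4,11-dimethyl-8-methylidenebicyclo[7.2.0]undec-4-en-11-yl]-3-[(2S)-2-methyloxiran-2-yl]prop-2-yn-1-ol (C16 epimers), via lithium acetylide 34 (not isolated)
Conditions: 33, n-BuLi, THF, −78 °C; then 30, −78 to −20 °C
Reagents that add atoms: none
Why: 1,2-Addition of the lithium acetylide to the hindered, non-enolisable aldehyde forms C16–C18; the carbinol centre is not controlled and disappears in step 22.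

Step 22
Reactants: 35 the propargylic alcohol
Product: 36 1-[(1S,4E,9R,11S)-4,11-dimethyl-8-methylidenebicyclo[7.2.0]undec-4-en-11-yl]-3-[(2S)-2-methyloxiran-2-yl]prop-2-yn-1-one
Conditions: Dess–Martin periodinane, NaHCO3, CH2Cl2, 0 °C
Reagents that add atoms: none
Why: Dess–Martin oxidation of the propargylic alcohol gives the ynone; epoxide and both alkenes are inert.

Step 23
Reactants: 36 the ynone
Product: 37 (2Z)-1-[(1S,4E,9R,11S)-4,11-dimethyl-8-methylidenebicyclo[7.2.0]undec-4-en-11-yl]-3-[(2S)-2-methyloxiran-2-yl]prop-2-en-1-one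
Conditions: H2 (1 atm), Pd on CaCO3 poisoned with Pb(OAc)2, quinoline, EtOAc, 0 °C, stopped after 1 equiv of H2
Reagents that add atoms: none
Why: Partial syn-hydrogenation of the alkyne on lead-poisoned palladium gives the Z-enone, the geometry that brings C16 and C20 within reach of one peroxide bridge.

Step 24
Reactants: 37 the Z-epoxy enone
Product: 39 (3R,6R)-3-[(1S,4E,9R,11S)-4,11-dimethyl-8-methylidenebicyclo[7.2.0]undec-4-en-11-yl]-6-(hydroxymethyl)-6-methyl-3,6-dihydro-1,2-dioxin-3-ol, via Z-hydroperoxy enone 38 (not isolated)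
Conditions: anhydrous H2O2 in Et2O (10 equiv), MoO2(acac)2 (5 mol %), 0 °C to rt, in the dark
Reagents that add atoms: hydrogen peroxide, OO
Why: Molybdenum-catalysed perhydrolysis opens the 2,2-disubstituted epoxide at the tertiary carbon C20 with inversion (giving 20R and the free C22 alcohol), and the cis-γ-hydroperoxy enone closes by 6-exo-trig addition of the hydroperoxide to the C16 carbonyl, C16 settling under thermodynamic control.

Step 25
Reactants: 39 the dioxinol diol
Product: 40 [(3R,6R)-6-[(1S,4E,9R,11S)-4,11-dimethyl-8-methylidenebicyclo[7.2.0]undec-4-en-11-yl]-6-hydroxy-3-methyl-3,6-dihydro-1,2-dioxin-3-yl]methyl acetate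
Conditions: Ac2O (1.2 equiv), pyridine, CH2Cl2, 0 °C
Reagents that add atoms: acetic anhydride, CC(=O)OC(C)=O
Why: Pyridine-mediated acetylation is selective for the primary alcohol over the tertiary hemiperketal hydroxyl.

Step 26
Reactants: 40 the dioxinol acetate
Product: 41 CNP0169860.1, [(3R,6R)-6-hydroxy-3-methyl-6-[(1S,4S,6S,10R,12S)-4,12-dimethyl-9-methylidene-5-oxatricyclo[8.2.0.0(4,6)]dodecan-12-yl]-3,6-dihydro-1,2-dioxin-3-yl]methyl acetate
Conditions: 3-chloroperoxybenzoic acid (1.05 equiv), NaHCO3, CH2Cl2, −20 to 0 °C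
Reagents that add atoms: 3-chloroperoxybenzoic acid, O=C(OO)c1cccc(Cl)c1
Why: Prilezhaev epoxidation: the strained trisubstituted E-alkene of ring B reacts much faster than the exo-methylene and the dioxine alkene, and syn-stereospecific attack on the exposed outer face of the favoured ring-B conformer should give the (5S,7S) oxirane, as in the known conversion of caryophyllene into its oxide.

Compound list
1 | pent-4-yn-1-ol | C#CCCCO | starting material
2 | pent-4-ynal | C#CCCC=O | intermediate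
3 | ethyl (2E)-2-methylhept-2-en-6-ynoate | C#CCC/C=C(\C)C(=O)OCC | intermediate
4 | (2E)-2-methylhept-2-en-6-yn-1-ol | C#CCC/C=C(\C)CO | intermediate
5 | tert-butyl{[(2E)-2-methylhept-2-en-6-yn-1-yl]oxy}diphenylsilane | C#CCC/C=C(\C)CO[Si](c1ccccc1)(c1ccccc1)C(C)(C)C | intermediate
6 | but-3-ynoic acid | C#CCC(=O)O | starting material
7 | 2,2,2-trifluoroethyl but-3-ynoate | C#CCC(=O)OCC(F)(F)F | intermediate
8 | 2,2,2-trifluoroethyl buta-2,3-dienoate | C=C=CC(=O)OCC(F)(F)F | intermediate
9 | 2,2,2-trifluoroethyl 2-[(2S,3S)-2-(but-3-yn-1-yl)-3-({[tert-butyl(diphenyl)silyl]oxy}methyl)-3-methylcyclobutylidene]acetate | C#CCC[C@H]1C(=CC(=O)OCC(F)(F)F)C[C@]1(C)CO[Si](c1ccccc1)(c1ccccc1)C(C)(C)C | intermediate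
10 | 2-[(2S,3S)-2-(but-3-yn-1-yl)-3-({[tert-butyl(diphenyl)silyl]oxy}methyl)-3-methylcyclobutylidene]ethan-1-ol | C#CCC[C@H]1C(=CCO)C[C@]1(C)CO[Si](c1ccccc1)(c1ccccc1)C(C)(C)C | intermediate
11 | N-{2-[(2S,3S)-2-(but-3-yn-1-yl)-3-({[tert-butyl(diphenyl)silyl]oxy}methyl)-3-methylcyclobutylidene]ethyl}-2-nitrobenzenesulfonohydrazide | C#CCC[C@H]1C(=CCN(N)S(=O)(=O)c2ccccc2[N+](=O)[O-])C[C@]1(C)CO[Si](c1ccccc1)(c1ccccc1)C(C)(C)C | intermediate
12 | {2-[(2S,3S)-2-(but-3-yn-1-yl)-3-({[tert-butyl(diphenyl)silyl]oxy}methyl)-3-methylcyclobutylidene]ethyl}diazene | C#CCC[C@H]1C(=CCN=N)C[C@]1(C)CO[Si](c1ccccc1)(c1ccccc1)C(C)(C)C | intermediate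
13 | tert-butyl{[(1S,2S)-2-(but-3-yn-1-yl)-3-ethenyl-1-methylcyclobutyl]methoxy}diphenylsilane (C12 epimers) | C#CCC[C@H]1C(C=C)C[C@]1(C)CO[Si](c1ccccc1)(c1ccccc1)C(C)(C)C | intermediate
14 | oxirane | C1CO1 | starting material
15 | {(1E)-4-[(1S,2S)-2-({[tert-butyl(diphenyl)silyl]oxy}methyl)-4-ethenyl-2-methylcyclobutyl]-2-methylbut-1-en-1-yl}dimethylalane | C[Al](C)/C=C(\C)CC[C@H]1C(C=C)C[C@]1(C)CO[Si](c1ccccc1)(c1ccccc1)C(C)(C)C | intermediate
16 | lithium butyl{(1E)-4-[(1S,2S)-2-({[tert-butyl(diphenyl)silyl]oxy}methyl)-4-ethenyl-2-methylcyclobutyl]-2-methylbut-1-en-1-yl}dimethylalanate | [Li+].CCCC[Al-](C)(C)/C=C(\C)CC[C@H]1C(C=C)C[C@]1(C)CO[Si](c1ccccc1)(c1ccccc1)C(C)(C)C | intermediate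
17 | (3E)-6-[(1S,2S)-2-({[tert-butyl(diphenyl)silyl]oxy}methyl)-4-ethenyl-2-methylcyclobutyl]-4-methylhex-3-en-1-ol (C12 epimers) | OCC/C=C(\C)CC[C@H]1C(C=C)C[C@]1(C)CO[Si](c1ccccc1)(c1ccccc1)C(C)(C)C | intermediate
18 | tert-butyl{[(1S,2S)-2-[(3E)-6-{[tert-butyl(dimethyl)silyl]oxy}-3-methylhex-3-en-1-yl]-3-ethenyl-1-methylcyclobutyl]methoxy}diphenylsilane (C12 epimers) | CC(C)(C)[Si](C)(C)OCC/C=C(\C)CC[C@H]1C(C=C)C[C@]1(C)CO[Si](c1ccccc1)(c1ccccc1)C(C)(C)C | intermediate
19 | 1-[(2S,3S)-2-[(3E)-6-{[tert-butyl(dimethyl)silyl]oxy}-3-methylhex-3-en-1-yl]-3-({[tert-butyl(diphenyl)silyl]oxy}methyl)-3-methylcyclobutyl]ethan-1-one (C12 epimers) | CC(C)(C)[Si](C)(C)OCC/C=C(\C)CC[C@H]1C(C(C)=O)C[C@]1(C)CO[Si](c1ccccc1)(c1ccccc1)C(C)(C)C | intermediate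
20 | 1-[(1R,2S,3S)-2-[(3E)-6-{[tert-butyl(dimethyl)silyl]oxy}-3-methylhex-3-en-1-yl]-3-({[tert-butyl(diphenyl)silyl]oxy}methyl)-3-methylcyclobutyl]ethan-1-one | CC(C)(C)[Si](C)(C)OCC/C=C(\C)CC[C@H]1[C@@H](C[C@]1(C)CO[Si](c2ccccc2)(c2ccccc2)C(C)(C)C)C(C)=O | intermediate
21 | hydrazone of 20, (1R,2S,3S) | CC(C)(C)[Si](C)(C)OCC/C=C(\C)CC[C@H]1[C@@H](C[C@]1(C)CO[Si](c2ccccc2)(c2ccccc2)C(C)(C)C)C(C)=NN | intermediate
22 | tert-butyl{[(3E)-6-[(1S,2S,4R)-2-({[tert-butyl(diphenyl)silyl]oxy}methyl)-4-(1-iodoethenyl)-2-methylcyclobutyl]-4-methylhex-3-en-1-yl]oxy}dimethylsilane | CC(C)(C)[Si](C)(C)OCC/C=C(\C)CC[C@H]1[C@@H](C[C@]1(C)CO[Si](c2ccccc2)(c2ccccc2)C(C)(C)C)C(I)=C | intermediate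
23 | (3E)-6-[(1S,2S,4R)-2-({[tert-butyl(diphenyl)silyl]oxy}methyl)-4-(1-iodoethenyl)-2-methylcyclobutyl]-4-methylhex-3-en-1-ol | OCC/C=C(\C)CC[C@H]1[C@@H](C[C@]1(C)CO[Si](c2ccccc2)(c2ccccc2)C(C)(C)C)C(I)=C | intermediate
24 | (3E)-6-[(1S,2S,4R)-2-({[tert-butyl(diphenyl)silyl]oxy}methyl)-4-(1-iodoethenyl)-2-methylcyclobutyl]-4-methylhex-3-enal | O=CC/C=C(\C)CC[C@H]1[C@@H](C[C@]1(C)CO[Si](c2ccccc2)(c2ccccc2)C(C)(C)C)C(I)=C | intermediate
25 | dichloro{1-[(1R,2S,3S)-3-({[tert-butyl(diphenyl)silyl]oxy}methyl)-3-methyl-2-[(3E)-3-methyl-6-oxohex-3-en-1-yl]cyclobutyl]ethenyl}chromium | O=CC/C=C(\C)CC[C@H]1[C@@H](C[C@]1(C)CO[Si](c2ccccc2)(c2ccccc2)C(C)(C)C)C(=C)[Cr](Cl)Cl | intermediate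
26 | (1S,4E,9R,11S)-11-({[tert-butyl(diphenyl)silyl]oxy}methyl)-4,11-dimethyl-8-methylidenebicyclo[7.2.0]undec-4-en-7-ol (C3 epimers) | C=C1C(O)C/C=C(\C)CC[C@H]2[C@H]1C[C@]2(C)CO[Si](c1ccccc1)(c1ccccc1)C(C)(C)C | intermediate
27 | (1S,4E,9R,11S)-11-({[tert-butyl(diphenyl)silyl]oxy}methyl)-4,11-dimethyl-8-methylidenebicyclo[7.2.0]undec-4-en-7-yl methyl carbonate (C3 epimers) | C=C1C(OC(=O)OC)C/C=C(\C)CC[C@H]2[C@H]1C[C@]2(C)CO[Si](c1ccccc1)(c1ccccc1)C(C)(C)C | intermediate
28 | tert-butyl{[(1S,4E,9R,11S)-4,11-dimethyl-8-methylidenebicyclo[7.2.0]undec-4-en-11-yl]methoxy}diphenylsilane | C=C1CC/C=C(\C)CC[C@H]2[C@H]1C[C@]2(C)CO[Si](c1ccccc1)(c1ccccc1)C(C)(C)C | intermediate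
29 | [(1S,4E,9R,11S)-4,11-dimethyl-8-methylidenebicyclo[7.2.0]undec-4-en-11-yl]methanol | C=C1CC/C=C(\C)CC[C@H]2[C@H]1C[C@]2(C)CO | intermediate
30 | (1S,4E,9R,11S)-4,11-dimethyl-8-methylidenebicyclo[7.2.0]undec-4-ene-11-carbaldehyde | C=C1CC/C=C(\C)CC[C@H]2[C@H]1C[C@]2(C)C=O | intermediate
31 | [(2S)-2-methyloxiran-2-yl]methanol | OC[C@@]1(C)CO1 | starting material
32 | (2R)-2-methyloxirane-2-carbaldehyde | O=C[C@@]1(C)CO1 | intermediate
33 | (2S)-2-ethynyl-2-methyloxirane | C#C[C@@]1(C)CO1 | intermediate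
34 | lithium [(2S)-2-methyloxiran-2-yl]acetylide | [Li]C#C[C@@]1(C)CO1 | intermediate
35 | 1-[(1S,4E,9R,11S)-4,11-dimethyl-8-methylidenebicyclo[7.2.0]undec-4-en-11-yl]-3-[(2S)-2-methyloxiran-2-yl]prop-2-yn-1-ol (C16 epimers) | C=C1CC/C=C(\C)CC[C@H]2[C@H]1C[C@]2(C)C(O)C#C[C@@]1(C)CO1 | intermediate
36 | 1-[(1S,4E,9R,11S)-4,11-dimethyl-8-methylidenebicyclo[7.2.0]undec-4-en-11-yl]-3-[(2S)-2-methyloxiran-2-yl]prop-2-yn-1-one | C=C1CC/C=C(\C)CC[C@H]2[C@H]1C[C@]2(C)C(=O)C#C[C@@]1(C)CO1 | intermediate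
37 | (2Z)-1-[(1S,4E,9R,11S)-4,11-dimethyl-8-methylidenebicyclo[7.2.0]undec-4-en-11-yl]-3-[(2S)-2-methyloxiran-2-yl]prop-2-en-1-one | C=C1CC/C=C(\C)CC[C@H]2[C@H]1C[C@]2(C)C(=O)/C=C\[C@@]1(C)CO1 | intermediate
38 | (2Z,4R)-1-[(1S,4E,9R,11S)-4,11-dimethyl-8-methylidenebicyclo[7.2.0]undec-4-en-11-yl]-4-hydroperoxy-5-hydroxy-4-methylpent-2-en-1-one | C=C1CC/C=C(\C)CC[C@H]2[C@H]1C[C@]2(C)C(=O)/C=C\[C@](C)(CO)OO | intermediate
39 | (3R,6R)-3-[(1S,4E,9R,11S)-4,11-dimethyl-8-methylidenebicyclo[7.2.0]undec-4-en-11-yl]-6-(hydroxymethyl)-6-methyl-3,6-dihydro-1,2-dioxin-3-ol | C=C1CC/C=C(\C)CC[C@H]2[C@H]1C[C@]2(C)[C@@]1(O)C=C[C@](C)(CO)OO1 | intermediate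
40 | [(3R,6R)-6-[(1S,4E,9R,11S)-4,11-dimethyl-8-methylidenebicyclo[7.2.0]undec-4-en-11-yl]-6-hydroxy-3-methyl-3,6-dihydro-1,2-dioxin-3-yl]methyl acetate | C=C1CC/C=C(\C)CC[C@H]2[C@H]1C[C@]2(C)[C@@]1(O)C=C[C@](C)(COC(C)=O)OO1 | intermediate
41 | CNP0169860.1, [(3R,6R)-6-hydroxy-3-methyl-6-[(1S,4S,6S,10R,12S)-4,12-dimethyl-9-methylidene-5-oxatricyclo[8.2.0.0(4,6)]dodecan-12-yl]-3,6-dihydro-1,2-dioxin-3-yl]methyl acetate | C=C1CC[C@@H]2O[C@@]2(C)CC[C@H]2[C@H]1C[C@]2(C)[C@@]1(O)C=C[C@](C)(COC(C)=O)OO1 | target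

Total step count: 26.
Longest linear sequence: 24 steps (steps 1–3, 5–19 and 21–26); steps 4 and 20 prepare the two side fragments.

Steps most likely to fail

Step 24. What may go wrong is attack of hydrogen peroxide at the primary epoxide carbon, ionisation at C20 with loss of configuration, transannular reaction of the acid-sensitive ring-B diene under the Lewis acid, and Z-to-E drift of the enone before ring closure. The fallback makes the O–O bond on the small fragment before it meets the ring system. It sets out from 33. Perhydrolysis (H2O2 in Et2O, catalytic H3PMo12O40) would give (2R)-2-hydroperoxy-2-methylbut-3-yn-1-ol F1. Silylation of both the hydroxyl and the hydroperoxyl group (Et3SiCl, imidazole) would give triethyl{[(2R)-2-methyl-2-(triethylsilylperoxy)but-3-yn-1-yl]oxy}silane F2. Its zinc acetylide (Zn(OTf)2, Et3N, toluene) would add to aldehyde 30 to give the propargylic alcohol F3. Dess–Martin oxidation would give the ynone F4, and semi-hydrogenation over Pd on CaCO3 poisoned with Pb(OAc)2 the Z-enone F5. HF·pyridine would then remove both silyl groups, and the freed hydroperoxide would close onto the ketone, so that the route is rejoined at 39.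

Step 15. What may go wrong is oligomerisation instead of nine-membered ring closure, reduction of the C–I bond without C–C bond formation, and conjugation or self-condensation of the β,γ-unsaturated aldehyde. The fallback forms the same C2–C3 bond by nickel-catalysed reductive alkyne–aldehyde macrocyclisation. It sets out from 22. Dehydroiodination (t-BuOK, THF) would give the terminal alkyne F6, acid-catalysed methanolysis the alcohol F7, and Dess–Martin oxidation the ynal F8. Ni(cod)2 with the bulky carbene 1,3-bis[2,6-bis(diphenylmethyl)-4-methylphenyl]imidazol-2-ylidene and Et3SiH under high dilution would join the internal alkyne carbon to the aldehyde and give the triethylsilyl ether F9 of the ring-B allylic alcohol. Pyridinium p-toluenesulfonate in MeOH would then return to 26.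

Step 5. What may go wrong is binding of the Lewis acid to the silyl ether oxygen, ionisation of the allylic C–O bond, weak enantiofacial discrimination, and loss of alkene geometry through a long-lived cation. The fallback replaces catalyst control by auxiliary control with separation of diastereomers. It sets out from 6 and 5. Esterification of 6 with (1R,2S,5R)-5-methyl-2-(2-phenylpropan-2-yl)cyclohexan-1-ol (DCC, then Et3N) would give the chiral allenoate F10. Its EtAlCl2-promoted [2+2] cycloaddition with 5 would give two diastereomeric adducts, from which the (2S,3S) adduct F11 is separated by chromatography. Reduction with i-Bu2AlH would release the auxiliary alcohol and rejoin the route at 10.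

Further compounds
F1 | step 24 | (2R)-2-hydroperoxy-2-methylbut-3-yn-1-ol | C#C[C@](C)(CO)OO
F2 | step 24 | triethyl{[(2R)-2-methyl-2-(triethylsilylperoxy)but-3-yn-1-yl]oxy}silane | C#C[C@](C)(CO[Si](CC)(CC)CC)OO[Si](CC)(CC)CC
F3 | step 24 | (4R)-1-[(1S,4E,9R,11S)-4,11-dimethyl-8-methylidenebicyclo[7.2.0]undec-4-en-11-yl]-4-methyl-5-(triethylsilyloxy)-4-(triethylsilylperoxy)pent-2-yn-1-ol (C16 epimers) | C=C1CC/C=C(\C)CC[C@H]2[C@H]1C[C@]2(C)C(O)C#C[C@](C)(CO[Si](CC)(CC)CC)OO[Si](CC)(CC)CC
F4 | step 24 | (4R)-1-[(1S,4E,9R,11S)-4,11-dimethyl-8-methylidenebicyclo[7.2.0]undec-4-en-11-yl]-4-methyl-5-(triethylsilyloxy)-4-(triethylsilylperoxy)pent-2-yn-1-one | C=C1CC/C=C(\C)CC[C@H]2[C@H]1C[C@]2(C)C(=O)C#C[C@](C)(CO[Si](CC)(CC)CC)OO[Si](CC)(CC)CC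
F5 | step 24 | (2Z,4R)-1-[(1S,4E,9R,11S)-4,11-dimethyl-8-methylidenebicyclo[7.2.0]undec-4-en-11-yl]-4-methyl-5-(triethylsilyloxy)-4-(triethylsilylperoxy)pent-2-en-1-one | C=C1CC/C=C(\C)CC[C@H]2[C@H]1C[C@]2(C)C(=O)/C=C\[C@](C)(CO[Si](CC)(CC)CC)OO[Si](CC)(CC)CC
F6 | step 15 | tert-butyl{[(3E)-6-[(1S,2S,4R)-2-({[tert-butyl(diphenyl)silyl]oxy}methyl)-4-ethynyl-2-methylcyclobutyl]-4-methylhex-3-en-1-yl]oxy}dimethylsilane | CC(C)(C)[Si](C)(C)OCC/C=C(\C)CC[C@H]1[C@@H](C[C@]1(C)CO[Si](c2ccccc2)(c2ccccc2)C(C)(C)C)C#C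
F7 | step 15 | (3E)-6-[(1S,2S,4R)-2-({[tert-butyl(diphenyl)silyl]oxy}methyl)-4-ethynyl-2-methylcyclobutyl]-4-methylhex-3-en-1-ol | OCC/C=C(\C)CC[C@H]1[C@@H](C[C@]1(C)CO[Si](c2ccccc2)(c2ccccc2)C(C)(C)C)C#C
F8 | step 15 | (3E)-6-[(1S,2S,4R)-2-({[tert-butyl(diphenyl)silyl]oxy}methyl)-4-ethynyl-2-methylcyclobutyl]-4-methylhex-3-enal | O=CC/C=C(\C)CC[C@H]1[C@@H](C[C@]1(C)CO[Si](c2ccccc2)(c2ccccc2)C(C)(C)C)C#C
F9 | step 15 | tert-butyl{[(1S,4E,9R,11S)-4,11-dimethyl-8-methylidene-7-(triethylsilyloxy)bicyclo[7.2.0]undec-4-en-11-yl]methoxy}diphenylsilane (C3 epimers) | C=C1C(O[Si](CC)(CC)CC)C/C=C(\C)CC[C@H]2[C@H]1C[C@]2(C)CO[Si](c1ccccc1)(c1ccccc1)C(C)(C)C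
F10 | step 5 | (1R,2S,5R)-5-methyl-2-(2-phenylpropan-2-yl)cyclohexyl buta-2,3-dienoate | C=C=CC(=O)O[C@@H]1C[C@H](C)CC[C@H]1C(C)(C)c1ccccc1
F11 | step 5 | (1R,2S,5R)-5-methyl-2-(2-phenylpropan-2-yl)cyclohexyl 2-[(2S,3S)-2-(but-3-yn-1-yl)-3-({[tert-butyl(diphenyl)silyl]oxy}methyl)-3-methylcyclobutylidene]acetate | C#CCC[C@H]1C(=CC(=O)O[C@@H]2C[C@H](C)CC[C@H]2C(C)(C)c2ccccc2)C[C@]1(C)CO[Si](c1ccccc1)(c1ccccc1)C(C)(C)C
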